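(The numbers in the tables stem from a simulated flask on assumed constants; noise was put on by code.)

Counting comes first: if each substrate molecule that becomes product takes one partner, which is my assumption, the partner charge puts a ceiling on conversion. In the flask, which is the violet run carried on, the partner charge over the two substrates charged together is 100%, and I call that share the partner ceiling. My decision is whether to leave this charge and wait until 4.0 min, or to change it.

in all of them: free catalyst 8.7 mM; racemization catalyst 5.1 mM; added ligand 23 mM

| flask | left-handed substrate | right-handed substrate | partner | remark | time |
|---|---|---|---|---|---|
| violet | 0.30 M | 0.30 M | 0.60 M | the very flask that is asked about, followed so far |  |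
| red | 0.15 M | 0.15 M | 0.60 M | run made earlier |  |
| flask | 0.30 M | 0.30 M | 0.600 M |  | 4.0 min |

| run | time / s | left-handed substrate / % | right-handed substrate / % |
|---|---|---|---|
| violet | 20.0 | 29 | 36 |
| violet | 40.0 | 18 | 31 |
| violet | 60.0 | 18 | 25 |
| violet | 80.0 | 17 | 22 |
| violet | 90.0 | 14 | 21 |
| red | 10.0 | 37 | 43 |
| red | 25.0 | 24 | 34 |
| red | 40.0 | 19 | 27 |
| red | 60.0 | 12 | 19 |
| red | 90.0 | 10 | 14 |

(each reading ± 2 percentage points)

- free catalyst is single-handed; left-handed substrate and right-handed substrate are mirror images of each other, charged as a racemate, each of them at the stated concentration
- an excess is below zero if the other one leads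

* part of the left-handed substrate and right-handed substrate charged together that has reacted at 4.0 min
* excess of left-handed product over right-handed product in the product at 4.0 min
* excess of right-handed substrate over left-handed substrate among what is left of the two at 4.0 min

At this ceiling, partner and substrate start equal and fall together. If the rate goes as substrate times partner, the inverse of the fraction left grows linearly in time, as in a second-order decay. The violet run has 35.0% left at 90.0 s, from two readings that each scatter by 2 percentage points, so the slope is 0.0206 s⁻¹. Carried to 4.0 min, this gives 83.2% reacted. But the slope read at 40.0 s is steeper, 0.0260 s⁻¹, so within the scatter the readings hint at a slowing decay, and my figure may be high. The ceiling stands above my figure, so on this reckoning the flask is still short of its ceiling at 4.0 min. I leave the partner as it is.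

The forecast gives 80% reacted, a product excess of 23% and a substrate excess of 10%, and it argues: “As the partner runs out, resolution weakens and racemization pulls the remaining substrate towards racemic”. Its conversion is lower than mine. For the two excesses I have no reckoning of my own.

The flask gives 82.1% reacted, a product excess of 25.2% and a substrate excess of 15.8%.

    partner + free catalyst + left-handed substrate → free catalyst + left-handed product (k = 7.20 M⁻² s⁻¹)
    partner + free catalyst + right-handed substrate → free catalyst + right-handed product (k = 3.40 M⁻² s⁻¹)
    left-handed substrate + racemization catalyst ⇌ right-handed substrate + racemization catalyst, rate k3*[racemization catalyst]*[left-handed substrate] forward; the back reaction follows from the equilibrium constant (k = 4.10 M⁻¹ s⁻¹)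
    racemization catalyst + added ligand ⇌ idle complex (K = 200 M⁻¹, k = 1.00 M⁻¹ s⁻¹)
    partner + free catalyst → spent catalyst (k = 0.00970 M⁻¹ s⁻¹)

In the flask, conversion stands 18 points under the ceiling, with 17% of the partner left. The neighbour charged with 0.36 M of partner, all else as in the flask, has a ceiling of 60.0%, below my 83.2%, which makes partner the limiting reagent there. That neighbour reaches 57.0% at 4.0 min, 3 points under its ceiling, with 4.49% of its partner left. Its product excess is 29.9%, and right-handed substrate leads left-handed by 5.94% among what remains.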